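**Plan**

- Atoms carry isoflavone numbering. The retrosynthesis first saturates C2=C3, then cuts C2–C3, so that C2 reverts to the methyl of a ring A methyl ether and C3 to a diazo carbon. It then cuts the C6–prenyl bond back to a 1,1-dimethylallyl ether on the C5 oxygen, and finally C4–C4a between 3,5-dimethoxyphenol and 4-hydroxyphenylacetic acid.
- The feature that allows this: C2 of ring C is a single CH bonded only to O1 and to the aryl-bearing C3, so it can come from the methyl carbon of a methoxyl ortho to the ketone on ring A.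
- Forward: rings A and B are bought and joined by Friedel–Crafts acylation. The prenyl group reaches C6 by O-allylation and Claisen rearrangement, the diazo group is installed, and ring C is closed last by carbenoid C–H insertion, then dehydrogenated and desilylated.
- Stereochemistry: the target has no stereocentre and no E/Z element. C3 of the isoflavanone is the only stereocentre made on the route; it forms racemic and is removed by the dehydrogenation.

Key step: step 8

Remark: both phenols are carried as triisopropylsilyl ethers. They tolerate DBU and lithium amide bases, should resist O-to-O silyl migration in the ortho-acyl enolates of steps 7 and 9, and place no C–H bond within insertion range of the carbenoid.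

**Route**

Step 1
Reactants: 1 3,5-dimethoxyphenol; 2 4-hydroxyphenylacetic acid
Product: 3 1-(2-hydroxy-4,6-dimethoxyphenyl)-2-(4-hydroxyphenyl)ethan-1-one
Conditions: BF3·OEt2 (neat), 85 °C; aq. NaOAc work-up
Reagents that add atoms: none
Why: BF3-mediated Friedel–Crafts acylation of the electron-rich phenol by the arylacetic acid should occur ortho to the free hydroxyl, where the product ketone is held as a boron chelate, to give the 2-hydroxy deoxybenzoin.

Step 2
Reactants: 3 1-(2-hydroxy-4,6-dimethoxyphenyl)-2-(4-hydroxyphenyl)ethan-1-one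
Product: 4 1-(2-hydroxy-4,6-dimethoxyphenyl)-2-[4-(triisopropylsilyloxy)phenyl]ethan-1-one
Conditions: i-Pr3SiCl (1.1 equiv), imidazole, DMF, 0 °C → rt
Reagents that add atoms: triisopropylsilyl chloride, CC(C)[Si](Cl)(C(C)C)C(C)C
Why: Silyl ether formation should be selective for the unhindered ring B phenol, because the ring A hydroxyl is hydrogen-bonded to the ketone and much less reactive towards the bulky chlorosilane.

Step 3
Reactants: 5 2-methylbut-3-en-2-ol
Product: 6 tert-butyl 2-methylbut-3-en-2-yl carbonate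
Conditions: n-BuLi, THF, −78 °C; Boc2O, −78 °C → rt
Reagents that add atoms: di-tert-butyl dicarbonate, CC(C)(C)OC(=O)OC(=O)OC(C)(C)C
Why: Acylation of the lithium alkoxide of the tertiary allylic alcohol with Boc2O is a standard carbonate synthesis and supplies the allyl donor for step 4.

Step 4
Reactants: 4 1-(2-hydroxy-4,6-dimethoxyphenyl)-2-[4-(triisopropylsilyloxy)phenyl]ethan-1-one; 6 tert-butyl 2-methylbut-3-en-2-yl carbonate
Product: 7 1-[2,4-dimethoxy-6-(2-methylbut-3-en-2-yloxy)phenyl]-2-[4-(triisopropylsilyloxy)phenyl]ethan-1-one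
Conditions: Pd(PPh3)4 (5 mol %), THF, 0 °C
Reagents that add atoms: none
Why: In this Tsuji–Trost O-allylation zerovalent palladium ionises the tertiary carbonate with loss of CO2, the released tert-butoxide deprotonates the chelated phenol, and at low temperature the phenoxide should attack the more substituted terminus of the 1,1-dimethylallyl palladium cation to give the tertiary ether under kinetic control.

Step 5
Reactants: 7 1-[2,4-dimethoxy-6-(2-methylbut-3-en-2-yloxy)phenyl]-2-[4-(triisopropylsilyloxy)phenyl]ethan-1-one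
Product: 9 1-[2-hydroxy-4,6-dimethoxy-3-(3-methylbut-2-en-1-yl)phenyl]-2-[4-(triisopropylsilyloxy)phenyl]ethan-1-one, via cyclohexadienone 8 (not isolated)
Conditions: PhNEt2, 130 °C
Reagents that add atoms: none
Why: In this aromatic Claisen rearrangement the [3,3] shift can only end productively at the free ortho carbon (the other ortho carbon bears the acyl group), the allyl unit is inverted to a prenyl group, and tautomerisation of dienone 8 restores the chelated phenol.

Step 6
Reactants: 9 1-[2-hydroxy-4,6-dimethoxy-3-(3-methylbut-2-en-1-yl)phenyl]-2-[4-(triisopropylsilyloxy)phenyl]ethan-1-one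
Product: 10 1-[4,6-dimethoxy-3-(3-methylbut-2-en-1-yl)-2-(triisopropylsilyloxy)phenyl]-2-[4-(triisopropylsilyloxy)phenyl]ethan-1-one
Conditions: i-Pr3SiOTf, 2,6-lutidine, CH2Cl2, 0 °C → rt
Reagents that add atoms: triisopropylsilyl trifluoromethanesulfonate, CC(C)[Si](OS(=O)(=O)C(F)(F)F)(C(C)C)C(C)C
Why: The strongly electrophilic silyl triflate with a hindered pyridine base should silylate even the chelated, doubly flanked phenol and so mask the O–H bond that would otherwise capture the carbenoid.

Step 7
Reactants: 10 1-[4,6-dimethoxy-3-(3-methylbut-2-en-1-yl)-2-(triisopropylsilyloxy)phenyl]-2-[4-(triisopropylsilyloxy)phenyl]ethan-1-one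
Product: 11 2-diazo-1-[4,6-dimethoxy-3-(3-methylbut-2-en-1-yl)-2-(triisopropylsilyloxy)phenyl]-2-[4-(triisopropylsilyloxy)phenyl]ethan-1-one
Conditions: 4-acetamidobenzenesulfonyl azide, DBU, MeCN, 0 °C → rt
Reagents that add atoms: 4-acetamidobenzenesulfonyl azide, CC(=O)Nc1ccc(cc1)S(=O)(=O)N=[N+]=[N-]
Why: In this Regitz diazo transfer the methylene flanked by the ketone and ring B is acidic enough for DBU, the enolate adds to the sulfonyl azide, and loss of the sulfonamide leaves the α-aryl-α-diazo ketone.

Step 8
Reactants: 11 2-diazo-1-[4,6-dimethoxy-3-(3-methylbut-2-en-1-yl)-2-(triisopropylsilyloxy)phenyl]-2-[4-(triisopropylsilyloxy)phenyl]ethan-1-one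
Product: 12 racemic 7-methoxy-6-(3-methylbut-2-en-1-yl)-5-(triisopropylsilyloxy)-3-[4-(triisopropylsilyloxy)phenyl]chroman-4-one
Conditions: Rh2(OAc)4 (2 mol %), CH2Cl2, 40 °C, slow addition of 11
Reagents that add atoms: none
Why: Proposed new method: Rh2(OAc)4 (divalent rhodium) should expel N2 from 11 and give a rhodium carbenoid at the future C3, stabilised by ring B as donor and by the ketone as acceptor; in a six-centre transition state a C–H bond of the neighbouring C8a methoxyl, activated by its oxygen lone pair, passes hydride character to this carbon while the C2–C3 bond forms and the metal is released. The closest known reaction type is the Rh2(OAc)4-catalysed intramolecular C–H insertion of ortho-alkoxyaryl α-diazo ketones at the carbon next to the ether oxygen, which gives chroman-4-ones; its use on a methyl ether C–H bond with an α-aryl carbenoid to reach an isoflavanone is the untested part. Ring C closes as a six-membered ring by 1,6 C–H insertion through C–C bond formation, O1–C2 being present from the start as the methyl ether. C3 is created as a stereocentre with no controlling element, so 12 is racemic, which is harmless because C3 becomes trigonal in step 9. The step needs chemoselectivity for this one methyl group over oxonium ylide chemistry, and the substrate should provide it: the C5 oxygen bears a bulky silyl group with no C–H bond within six-membered reach, the C7 methoxyl is para to the ketone, the prenyl chain is meta to it and cannot reach the carbenoid, and an ylide at the aryl methyl ether oxygen forms reversibly and has no easy shift open to a methyl group.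

Step 9
Reactants: 12 racemic 7-methoxy-6-(3-methylbut-2-en-1-yl)-5-(triisopropylsilyloxy)-3-[4-(triisopropylsilyloxy)phenyl]chroman-4-one
Product: 15 7-methoxy-6-(3-methylbut-2-en-1-yl)-5-(triisopropylsilyloxy)-3-[4-(triisopropylsilyloxy)phenyl]-4H-chromen-4-one, via C3 phenylselenide 13 (not isolated), via C3 selenoxide 14 (not isolated)
Conditions: LiN(SiMe3)2, THF, −78 °C; PhSeCl, −78 °C; then 30% H2O2, pyridine, CH2Cl2, 0 °C → rt
Reagents that add atoms: none
Why: C3 is the only enolisable position, so the lithium enolate should be selenenylated there, and oxidation to the selenoxide triggers the Reich syn elimination towards C2, the only carbon with a β-hydrogen, which installs the chromone double bond and removes the C3 stereocentre.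

Step 10
Reactants: 15 7-methoxy-6-(3-methylbut-2-en-1-yl)-5-(triisopropylsilyloxy)-3-[4-(triisopropylsilyloxy)phenyl]-4H-chromen-4-one
Product: 16 Gancaonin G
Conditions: Bu4NF, AcOH, THF, 0 °C
Reagents that add atoms: none
Why: Fluoride should cleave both aryl silyl ethers, and the acetic acid buffer keeps the medium from becoming basic enough to open the chromone ring.

**Compound list**

1 | 3,5-dimethoxyphenol | COc1cc(O)cc(OC)c1 | starting material
2 | 4-hydroxyphenylacetic acid | OC(=O)Cc1ccc(O)cc1 | starting material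
3 | 1-(2-hydroxy-4,6-dimethoxyphenyl)-2-(4-hydroxyphenyl)ethan-1-one | COc1cc(O)c(C(=O)Cc2ccc(O)cc2)c(OC)c1 | intermediate
4 | 1-(2-hydroxy-4,6-dimethoxyphenyl)-2-[4-(triisopropylsilyloxy)phenyl]ethan-1-one | COc1cc(O)c(C(=O)Cc2ccc(O[Si](C(C)C)(C(C)C)C(C)C)cc2)c(OC)c1 | intermediate
5 | 2-methylbut-3-en-2-ol | CC(C)(O)C=C | starting material
6 | tert-butyl 2-methylbut-3-en-2-yl carbonate | CC(C)(C)OC(=O)OC(C)(C)C=C | intermediate
7 | 1-[2,4-dimethoxy-6-(2-methylbut-3-en-2-yloxy)phenyl]-2-[4-(triisopropylsilyloxy)phenyl]ethan-1-one | COc1cc(OC(C)(C)C=C)c(C(=O)Cc2ccc(O[Si](C(C)C)(C(C)C)C(C)C)cc2)c(OC)c1 | intermediate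
8 | racemic 3,5-dimethoxy-6-(3-methylbut-2-en-1-yl)-2-{[4-(triisopropylsilyloxy)phenyl]acetyl}cyclohexa-2,4-dien-1-one | COC1=CC(OC)=C(C(=O)Cc2ccc(O[Si](C(C)C)(C(C)C)C(C)C)cc2)C(=O)C1CC=C(C)C | intermediate
9 | 1-[2-hydroxy-4,6-dimethoxy-3-(3-methylbut-2-en-1-yl)phenyl]-2-[4-(triisopropylsilyloxy)phenyl]ethan-1-one | COc1cc(OC)c(C(=O)Cc2ccc(O[Si](C(C)C)(C(C)C)C(C)C)cc2)c(O)c1CC=C(C)C | intermediate
10 | 1-[4,6-dimethoxy-3-(3-methylbut-2-en-1-yl)-2-(triisopropylsilyloxy)phenyl]-2-[4-(triisopropylsilyloxy)phenyl]ethan-1-one | COc1cc(OC)c(C(=O)Cc2ccc(O[Si](C(C)C)(C(C)C)C(C)C)cc2)c(O[Si](C(C)C)(C(C)C)C(C)C)c1CC=C(C)C | intermediate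
11 | 2-diazo-1-[4,6-dimethoxy-3-(3-methylbut-2-en-1-yl)-2-(triisopropylsilyloxy)phenyl]-2-[4-(triisopropylsilyloxy)phenyl]ethan-1-one | COc1cc(OC)c(C(=O)C(=[N+]=[N-])c2ccc(O[Si](C(C)C)(C(C)C)C(C)C)cc2)c(O[Si](C(C)C)(C(C)C)C(C)C)c1CC=C(C)C | intermediate
12 | racemic 7-methoxy-6-(3-methylbut-2-en-1-yl)-5-(triisopropylsilyloxy)-3-[4-(triisopropylsilyloxy)phenyl]chroman-4-one | COc1cc2OCC(c3ccc(O[Si](C(C)C)(C(C)C)C(C)C)cc3)C(=O)c2c(O[Si](C(C)C)(C(C)C)C(C)C)c1CC=C(C)C | intermediate
13 | racemic 7-methoxy-6-(3-methylbut-2-en-1-yl)-3-(phenylselanyl)-5-(triisopropylsilyloxy)-3-[4-(triisopropylsilyloxy)phenyl]chroman-4-one | COc1cc2OCC([Se]c3ccccc3)(c3ccc(O[Si](C(C)C)(C(C)C)C(C)C)cc3)C(=O)c2c(O[Si](C(C)C)(C(C)C)C(C)C)c1CC=C(C)C | intermediate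
14 | 7-methoxy-6-(3-methylbut-2-en-1-yl)-3-(phenylseleninyl)-5-(triisopropylsilyloxy)-3-[4-(triisopropylsilyloxy)phenyl]chroman-4-one (racemic, both configurations at selenium) | COc1cc2OCC([Se](=O)c3ccccc3)(c3ccc(O[Si](C(C)C)(C(C)C)C(C)C)cc3)C(=O)c2c(O[Si](C(C)C)(C(C)C)C(C)C)c1CC=C(C)C | intermediate
15 | 7-methoxy-6-(3-methylbut-2-en-1-yl)-5-(triisopropylsilyloxy)-3-[4-(triisopropylsilyloxy)phenyl]-4H-chromen-4-one | COc1cc2occ(-c3ccc(O[Si](C(C)C)(C(C)C)C(C)C)cc3)c(=O)c2c(O[Si](C(C)C)(C(C)C)C(C)C)c1CC=C(C)C | intermediate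
16 | Gancaonin G, 5-hydroxy-3-(4-hydroxyphenyl)-7-methoxy-6-(3-methylbut-2-en-1-yl)-4H-chromen-4-one | COc1cc2occ(-c3ccc(O)cc3)c(=O)c2c(O)c1CC=C(C)C | target

**Step count**

Total: 10 steps. Longest linear sequence: 9 steps (steps 1, 2 and 4 to 10, from 3,5-dimethoxyphenol); step 3 is a one-step side branch.

**Steps most likely to fail**

Step 8. The carbenoid may be diverted before it inserts: attack by the ortho ether oxygen with subsequent methyl shift, Wolff rearrangement, or carbenoid dimerisation could all outrun insertion into a primary C–H bond. The fallback closes ring C by the classical deoxybenzoin route while keeping the roles of the two ortho oxygens. Setting out from 10, BCl3 in CH2Cl2 at −78 °C should cleave only the methyl ether ortho to the ketone through the boron chelate, giving 1-[6-hydroxy-4-methoxy-3-(3-methylbut-2-en-1-yl)-2-(triisopropylsilyloxy)phenyl]-2-[4-(triisopropylsilyloxy)phenyl]ethan-1-one F1. Heating F1 with N,N-dimethylformamide dimethyl acetal in toluene should supply C2 as the enaminone (E)-3-(dimethylamino)-1-[6-hydroxy-4-methoxy-3-(3-methylbut-2-en-1-yl)-2-(triisopropylsilyloxy)phenyl]-2-[4-(triisopropylsilyloxy)phenyl]prop-2-en-1-one F2. F2 should cyclise in the flask through the free phenol with loss of dimethylamine and rejoin the route at 15, so that steps 7 to 9 are bypassed.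

Step 4. The chelated phenoxide may attack the allyl palladium cation sluggishly, and the tertiary ether may be re-ionised by palladium and drift to the linear O-prenyl ether. The fallback sets out from 4. Alkylation with 3-chloro-3-methylbut-1-yne (K2CO3, KI, catalytic CuI, acetone, reflux) should give the tertiary propargyl ether 1-[2,4-dimethoxy-6-(2-methylbut-3-yn-2-yloxy)phenyl]-2-[4-(triisopropylsilyloxy)phenyl]ethan-1-one F3. Semi-hydrogenation of F3 with H2 over Pd/CaCO3 poisoned with Pb(OAc)2, in the presence of quinoline, returns to the route at 7.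

Step 9. C-selenenylation at the hindered tertiary enolate carbon may be slow, and the peroxyseleninic acid formed from the expelled selenium fragment may epoxidise the prenyl double bond. The fallback sets out from 12. The enolate is trapped with Me3SiCl as 7-methoxy-6-(3-methylbut-2-en-1-yl)-5-(triisopropylsilyloxy)-3-[4-(triisopropylsilyloxy)phenyl]-4-(trimethylsilyloxy)-2H-chromene F4. Saegusa–Ito oxidation of F4 with Pd(OAc)2 (divalent palladium) in MeCN proceeds through a palladium enolate and β-hydride elimination from C2 with no peroxide present, and rejoins the route at 15.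

**Further compounds**

F1 | step 8 | 1-[6-hydroxy-4-methoxy-3-(3-methylbut-2-en-1-yl)-2-(triisopropylsilyloxy)phenyl]-2-[4-(triisopropylsilyloxy)phenyl]ethan-1-one | COc1cc(O)c(C(=O)Cc2ccc(O[Si](C(C)C)(C(C)C)C(C)C)cc2)c(O[Si](C(C)C)(C(C)C)C(C)C)c1CC=C(C)C
F2 | step 8 | (E)-3-(dimethylamino)-1-[6-hydroxy-4-methoxy-3-(3-methylbut-2-en-1-yl)-2-(triisopropylsilyloxy)phenyl]-2-[4-(triisopropylsilyloxy)phenyl]prop-2-en-1-one | COc1cc(O)c(C(=O)/C(=C/N(C)C)c2ccc(O[Si](C(C)C)(C(C)C)C(C)C)cc2)c(O[Si](C(C)C)(C(C)C)C(C)C)c1CC=C(C)C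
F3 | step 4 | 1-[2,4-dimethoxy-6-(2-methylbut-3-yn-2-yloxy)phenyl]-2-[4-(triisopropylsilyloxy)phenyl]ethan-1-one | COc1cc(OC(C)(C)C#C)c(C(=O)Cc2ccc(O[Si](C(C)C)(C(C)C)C(C)C)cc2)c(OC)c1
F4 | step 9 | 7-methoxy-6-(3-methylbut-2-en-1-yl)-5-(triisopropylsilyloxy)-3-[4-(triisopropylsilyloxy)phenyl]-4-(trimethylsilyloxy)-2H-chromene | COc1cc2OCC(c3ccc(O[Si](C(C)C)(C(C)C)C(C)C)cc3)=C(O[Si](C)(C)C)c2c(O[Si](C(C)C)(C(C)C)C(C)C)c1CC=C(C)C
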